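Assumption: 5,7-dihydroxy-2,2-dimethyl-4H-1,3-benzodioxin-4-one (9), the acetonide of 2,4,6-trihydroxybenzoic acid, is taken as a catalogue compound and used as bought.

## The problem

Kuwanon T is an achiral flavone. Ring A is a 5,7-dihydroxylated benzo ring, ring C is the 4-pyranone, and ring B, bound to C2 through C1', is a resorcinol ring with hydroxyls at C2' and C4'. There are no stereocentres, so the task is one of regiochemistry and chemoselectivity. The first difficulty is C3 of ring C: it is a fully substituted olefinic carbon wedged between the C4 carbonyl and the ortho-substituted ring B, and a prenyl group cannot be put there by simple alkylation of a finished flavone. The second is C3' of ring B, where the other prenyl group sits between the oxygens at C2' and C4', the most hindered nucleophilic position of that ring. The third is sensitivity: a prenyl group next to a free phenol closes to a 2,2-dimethylchroman under acid, is attacked by electrophilic halogen and by oxidants, and is reduced under hydrogenolysis, so acid cyclodehydration, acid-labile or benzyl protecting groups and late C3 halogenation are all unsafe, and the four phenols must be unveiled under neutral conditions. The feature that opens a way out lies in ring C itself: C3 stands between C4 and C2, and both are carboxyl carbons in disguise, C4 that of a ring A salicylic acid (2,4,6-trihydroxybenzoic acid) and C2 that of the ring B benzoic acid held as an aryl ester on O1. C3 with its whole prenyl chain can therefore enter as one phosphorus ylide carbon that is acylated once (C3–C4) and then olefinates the O1–C2 ester carbonyl (C2=C3), which closes ring C at carbon, without acid, with the prenyl group already in place.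

## Retrosynthesis

**19 to 18.** The four O–H bonds of 19 are traced back to four O–allyl bonds in 18. Allyl ethers are chosen over silyl, acetal or benzyl ethers because they survive strong base, ylides and 110 °C, and are removed by a zerovalent palladium catalyst and an amine, conditions that leave a C-prenyl group untouched. One kind of group on all four oxygens means a single final step. The forward reaction must cleave four aryl ethers without C-allylating ring A.

**18 to 15 and 8 (key disconnection).** In 18 the C2=C3 double bond and the O1–C2 bond are cut. This leads through the aroyloxy ylide 17 to the keto ylide 15 (ring A, C4, C3 and the C3 prenyl chain) and the ring B acid 8, activated as its chloride 16. The neighbouring cuts were weighed: O1–C2 closure by dehydration needs acid, and cutting the C3–prenyl bond needs halogenation of a prenylated flavone. The chosen cut needs neither, and forms the hindered tetrasubstituted olefin inside a six-membered transition state. The precursors are an acyclic ylide and a benzoic acid, with no ring C. The forward reaction must esterify the phenol of 15 selectively and then olefinate an electron-rich, ortho-substituted ester carbonyl.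

**15 to 10 and 13.** The C3–C4 bond of 15 is cut to the benzodioxinone 10 and the non-stabilised ylide 14, made from the phosphonium salt 13. The acetal ring of 10 masks exactly O1 and the C4 carboxyl. Acylation of 14 at C4 opens the ring and releases the O1 phenol, so no separate deprotection or differentiation of the ring A oxygens is needed. The forward reaction asks a bulky ylide to attack a hindered acylal carbonyl.

**10 to 9; 13 to 11 and 12.** The two allyl ethers of 10 come from the diol 9 and allyl bromide 6. The salt 13 comes from the homoprenyl bromide 11 and triphenylphosphine 12, so that C3 and its prenyl chain are bought as one six-carbon unit. Both are routine alkylations.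

**8 to 7 to 5.** The acid 8 is traced to its methyl ester 7, and the two allyl ethers of 7 to the diol 5 and 6. The ester is kept until the phenols are capped because the free salicylic acid would decarboxylate or O-acylate itself. The forward steps are a Williamson etherification of a chelated, flanked phenol and a saponification.

**5 to 4 to 3 to 1 and 2.** The C3'–prenyl bond of 5 is cut by an aromatic Claisen transform to the tertiary allyl ether 4. That ether comes from the propargyl ether 3 by semihydrogenation, and 3 from methyl 2,4-dihydroxybenzoate 1 and the propargylic chloride 2. Direct C-prenylation of 1 was rejected because it gives mixtures of C3, C5 and O-alkylation. The sigmatropic shift delivers the chain with allylic inversion, so the 1,1-dimethylallyl ether gives the normal prenyl group. The forward reaction needs the shift to go to C3 rather than C5, which the chelated 2-hydroxyl should favour.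

## Roads not taken

**Alternative 1:** The most obvious plan cuts the C3–prenyl bond of a finished flavone and closes ring C at O1–C2. A Baker–Venkataraman acyl shift and acid cyclodehydration would give the 3-unsubstituted flavone A1. Iodination at C3 would give the iodide A2, and a Stille coupling with a prenylstannane would install the chain. The chosen plan is better on three counts. Electrophilic iodine on A1 meets the 3'-prenyl olefin as well as C3. Ring closure and the usual acetal protecting groups both need acid, which a prenyl group flanked by two phenols does not tolerate. And allyl transfer from tin can deliver the chain at either terminus, giving reverse-prenyl product. Three operations after ring formation are spent on one carbon–carbon bond.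

**Alternative 2:** A more original cut uses O2' as a relay. In the 2'-O-prenyl ether A3 the array O2'–C2'=C1'–C2=C3 allows a first [3,3] shift of the prenyl group to C1' and a second [3,3] shift from C1' to C3. The two allylic inversions restore the normal prenyl group, and tautomerisation frees the 2'-hydroxyl. The weakness is structural: from C1' the chain can equally shift to C5', the unsubstituted position para to O2', and nothing in this target blocks that path. The step also needs about 180–200 °C while a free 2'-hydroxyl appears next to the 3'-prenyl group. A3 itself still requires a full flavone synthesis with O2' differentiated. The chosen plan has no regiochemical branch at C3 and stays at or below 110 °C.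

**Alternative 3:** Ring C can also be cut at C4–C4a and O1–C2, a Mentzer-type thermal condensation of free phloroglucinol with the α-prenyl β-keto ester A4 through an aroylketene. It is the shortest plan on paper and needs no ring A protection. It fails on ring B protection at about 240 °C: allyl ethers rearrange, and a silyl ether on O2' sits next to the ketene and can be captured to a 4-oxycoumarin. No group that is removable without acid is safe there. The chosen plan reaches the same C–C logic under mild conditions.

Key step: step 9

## Route

**Step 1**
Reactants: 1 methyl 2,4-dihydroxybenzoate; 2 3-chloro-3-methylbut-1-yne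
Product: 3 methyl 2-hydroxy-4-[(2-methylbut-3-yn-2-yl)oxy]benzoate
Conditions: 2, DBU, CuCl2 (cat.), MeCN, 0 °C → rt
Reagents that add atoms: 3-chloro-3-methylbut-1-yne, C#CC(C)(C)Cl
Why: Copper-catalysed propargylic etherification of phenols with tertiary propargylic chlorides is well established; the 4-hydroxyl is the more acidic and is not chelated, whereas the 2-hydroxyl is hydrogen-bonded to the ester and should stay free.

**Step 2**
Reactants: 3 methyl 2-hydroxy-4-[(2-methylbut-3-yn-2-yl)oxy]benzoate
Product: 4 methyl 2-hydroxy-4-[(2-methylbut-3-en-2-yl)oxy]benzoate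
Conditions: H2 (1 atm), Pd/CaCO3 poisoned with Pb(OAc)2, quinoline, EtOAc, rt
Reagents that add atoms: none
Why: Lindlar semihydrogenation of a terminal alkyne to the vinyl group; the poisoned catalyst should stop at the alkene and leave the aryl ether intact.

**Step 3**
Reactants: 4 methyl 2-hydroxy-4-[(2-methylbut-3-en-2-yl)oxy]benzoate
Product: 5 methyl 2,4-dihydroxy-3-(3-methylbut-2-en-1-yl)benzoate
Conditions: PhNEt2, 150 °C, argon
Reagents that add atoms: none
Why: Aromatic Claisen rearrangement; the [3,3] shift inverts the 1,1-dimethylallyl unit to a normal prenyl group, and the chelate between the 2-hydroxyl and the ester should direct the shift to C3 between the two oxygens rather than to C5, while the basic solvent suppresses chroman formation.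

**Step 4**
Reactants: 5 methyl 2,4-dihydroxy-3-(3-methylbut-2-en-1-yl)benzoate; 6 allyl bromide
Product: 7 methyl 3-(3-methylbut-2-en-1-yl)-2,4-bis(prop-2-en-1-yloxy)benzoate
Conditions: 6, K2CO3, DMF, 60 °C
Reagents that add atoms: allyl bromide, C=CCBr
Why: Williamson etherification of both phenols; the chelated and flanked 2-hydroxyl needs the polar solvent and gentle heating, which is far below the temperature at which allyl aryl ethers rearrange.

**Step 5**
Reactants: 7 methyl 3-(3-methylbut-2-en-1-yl)-2,4-bis(prop-2-en-1-yloxy)benzoate
Product: 8 3-(3-methylbut-2-en-1-yl)-2,4-bis(prop-2-en-1-yloxy)benzoic acid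
Conditions: LiOH, THF/MeOH/H2O, 60 °C; then 1 M HCl to pH 3, 0 °C
Reagents that add atoms: lithium hydroxide, [Li+].[OH-]
Why: Saponification of a methyl benzoate; with both phenols capped as ethers the prenyl group has no neighbouring hydroxyl and should tolerate the brief cold acidification.

**Step 6**
Reactants: 9 5,7-dihydroxy-2,2-dimethyl-4H-1,3-benzodioxin-4-one; 6 allyl bromide
Product: 10 2,2-dimethyl-5,7-bis(prop-2-en-1-yloxy)-4H-1,3-benzodioxin-4-one
Conditions: 6, K2CO3, DMF, 50 °C
Reagents that add atoms: allyl bromide, C=CCBr
Why: Williamson etherification of both phenols of the benzodioxinone, a standard operation on this acetonide; anhydrous carbonate leaves the acylal ring closed.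

**Step 7**
Reactants: 11 5-bromo-2-methylpent-2-ene; 12 triphenylphosphine
Product: 13 (4-methylpent-3-en-1-yl)triphenylphosphonium bromide
Conditions: toluene, 110 °C
Reagents that add atoms: triphenylphosphine, c1ccc(cc1)P(c1ccccc1)c1ccccc1
Why: Quaternisation of triphenylphosphine by a primary alkyl bromide (SN2); the salt should crystallise from the hot solvent.

**Step 8**
Reactants: 13 (4-methylpent-3-en-1-yl)triphenylphosphonium bromide; 10 2,2-dimethyl-5,7-bis(prop-2-en-1-yloxy)-4H-1,3-benzodioxin-4-one
Product: 15 1-[2-hydroxy-4,6-bis(prop-2-en-1-yloxy)phenyl]-5-methyl-2-(triphenyl-λ5-phosphanylidene)hex-4-en-1-one, via phosphorus ylide 14 (not isolated)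
Conditions: 13 (2.5 equiv), KN(SiMe3)2 (2.5 equiv), THF, 0 °C; then 10, 0 °C → rt; pH 7 buffer
Reagents that add atoms: none
Why: C-Acylation of a non-stabilised phosphorus ylide by an activated ester: the ylide carbon attacks the acylal carbonyl C4 of 10, the ring opens with loss of the acetal ketone, and the released O1 phenoxide deprotonates the acylphosphonium to the stabilised keto ylide 15; the excess ylide covers what the liberated ketone consumes.

**Step 9**
Reactants: 15 1-[2-hydroxy-4,6-bis(prop-2-en-1-yloxy)phenyl]-5-methyl-2-(triphenyl-λ5-phosphanylidene)hex-4-en-1-one; 8 3-(3-methylbut-2-en-1-yl)-2,4-bis(prop-2-en-1-yloxy)benzoic acid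
Product: 18 3-(3-methylbut-2-en-1-yl)-2-[3-(3-methylbut-2-en-1-yl)-2,4-bis(prop-2-en-1-yloxy)phenyl]-5,7-bis(prop-2-en-1-yloxy)-4H-chromen-4-one, via acid chloride 16 (not isolated), via aroyloxy ylide 17 (not isolated)
Conditions: 8, 1-chloro-N,N,2-trimethylprop-1-en-1-amine, CH2Cl2, 0 °C → rt; then 15, Et3N, DMAP (cat.), toluene, rt → 110 °C
Reagents that add atoms: none
Why: The acid 8 is turned into its chloride 16 under neutral conditions, and the phenol of 15, acidified by its hydrogen bond to the ylide carbonyl, is acylated by 16 to give the aryl ester 17; the ylide carbon is already fully substituted and cannot be acylated productively, and acylation at the ylide oxygen is reversible and passes the aroyl group on to the phenoxide. On heating, the ylide carbon C3 adds to the ester carbonyl carbon C2 (6-exo-trig closure of ring C, the only ring formed), the oxaphosphetane collapses with loss of the phosphine oxide, and the C2=C3 bond of the pyranone is formed directly, so ring C is closed at carbon and no dehydration is needed. The closest known reaction type is the intramolecular Wittig olefination of ester carbonyls by 2-acyloxyphenacylidene phosphoranes, which gives chromones and flavones in hot toluene. No stereocentre is formed and the olefin geometry is fixed by the ring. The selectivity needed is olefination over loss of the aroyl group: if the adduct expelled the ring A phenoxide instead, that phenoxide would remain placed to add back to C2, so both paths should converge on 18. The α-prenyl group makes the ylide carbon more hindered but also more electron-rich than in the unsubstituted parent, and the six-membered transition state, the new P=O bond and the conjugated pyranone should carry the closure. At 110 °C the four allyl ethers stay below the threshold of the aromatic Claisen rearrangement, and no acid, halogen or oxidant touches the two prenyl groups.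

**Step 10**
Reactants: 18 3-(3-methylbut-2-en-1-yl)-2-[3-(3-methylbut-2-en-1-yl)-2,4-bis(prop-2-en-1-yloxy)phenyl]-5,7-bis(prop-2-en-1-yloxy)-4H-chromen-4-one
Product: 19 Kuwanon T, 5,7-dihydroxy-2-[2,4-dihydroxy-3-(3-methylbut-2-en-1-yl)phenyl]-3-(3-methylbut-2-en-1-yl)-4H-chromen-4-one
Conditions: Pd(PPh3)4 (cat.), morpholine, THF, rt, degassed, argon; work-up with pH 5 phosphate buffer
Reagents that add atoms: none
Why: Tsuji–Trost deallylation: zerovalent palladium ionises each aryl allyl ether to a π-allyl complex and a phenoxide, and morpholine captures the allyl unit; the C-prenyl groups have no leaving group and are not touched, and excluding air prevents palladium-mediated oxidative cyclisation of the freed ortho-prenyl phenol.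

## Compound list

1 | methyl 2,4-dihydroxybenzoate | COC(=O)c1ccc(O)cc1O | starting material
2 | 3-chloro-3-methylbut-1-yne | C#CC(C)(C)Cl | starting material
3 | methyl 2-hydroxy-4-[(2-methylbut-3-yn-2-yl)oxy]benzoate | COC(=O)c1ccc(OC(C)(C)C#C)cc1O | intermediate
4 | methyl 2-hydroxy-4-[(2-methylbut-3-en-2-yl)oxy]benzoate | COC(=O)c1ccc(OC(C)(C)C=C)cc1O | intermediate
5 | methyl 2,4-dihydroxy-3-(3-methylbut-2-en-1-yl)benzoate | COC(=O)c1ccc(O)c(CC=C(C)C)c1O | intermediate
6 | allyl bromide (3-bromoprop-1-ene) | C=CCBr | starting material
7 | methyl 3-(3-methylbut-2-en-1-yl)-2,4-bis(prop-2-en-1-yloxy)benzoate | COC(=O)c1ccc(OCC=C)c(CC=C(C)C)c1OCC=C | intermediate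
8 | 3-(3-methylbut-2-en-1-yl)-2,4-bis(prop-2-en-1-yloxy)benzoic acid | OC(=O)c1ccc(OCC=C)c(CC=C(C)C)c1OCC=C | intermediate
9 | 5,7-dihydroxy-2,2-dimethyl-4H-1,3-benzodioxin-4-one | CC1(C)OC(=O)c2c(O)cc(O)cc2O1 | starting material
10 | 2,2-dimethyl-5,7-bis(prop-2-en-1-yloxy)-4H-1,3-benzodioxin-4-one | CC1(C)OC(=O)c2c(OCC=C)cc(OCC=C)cc2O1 | intermediate
11 | 5-bromo-2-methylpent-2-ene | CC(C)=CCCBr | starting material
12 | triphenylphosphine | c1ccc(cc1)P(c1ccccc1)c1ccccc1 | starting material
13 | (4-methylpent-3-en-1-yl)triphenylphosphonium bromide | CC(C)=CCC[P+](c1ccccc1)(c1ccccc1)c1ccccc1.[Br-] | intermediate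
14 | (4-methylpent-3-en-1-ylidene)triphenyl-λ5-phosphane | CC(C)=CCC=P(c1ccccc1)(c1ccccc1)c1ccccc1 | intermediate
15 | 1-[2-hydroxy-4,6-bis(prop-2-en-1-yloxy)phenyl]-5-methyl-2-(triphenyl-λ5-phosphanylidene)hex-4-en-1-one | CC(C)=CCC(=P(c1ccccc1)(c1ccccc1)c1ccccc1)C(=O)c1c(O)cc(OCC=C)cc1OCC=C | intermediate
16 | 3-(3-methylbut-2-en-1-yl)-2,4-bis(prop-2-en-1-yloxy)benzoyl chloride | O=C(Cl)c1ccc(OCC=C)c(CC=C(C)C)c1OCC=C | intermediate
17 | 2-[5-methyl-2-(triphenyl-λ5-phosphanylidene)hex-4-enoyl]-3,5-bis(prop-2-en-1-yloxy)phenyl 3-(3-methylbut-2-en-1-yl)-2,4-bis(prop-2-en-1-yloxy)benzoate | CC(C)=CCC(=P(c1ccccc1)(c1ccccc1)c1ccccc1)C(=O)c1c(OC(=O)c2ccc(OCC=C)c(CC=C(C)C)c2OCC=C)cc(OCC=C)cc1OCC=C | intermediate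
18 | 3-(3-methylbut-2-en-1-yl)-2-[3-(3-methylbut-2-en-1-yl)-2,4-bis(prop-2-en-1-yloxy)phenyl]-5,7-bis(prop-2-en-1-yloxy)-4H-chromen-4-one | C=CCOc1cc(OCC=C)c2c(c1)oc(-c1ccc(OCC=C)c(CC=C(C)C)c1OCC=C)c(CC=C(C)C)c2=O | intermediate
19 | Kuwanon T, 5,7-dihydroxy-2-[2,4-dihydroxy-3-(3-methylbut-2-en-1-yl)phenyl]-3-(3-methylbut-2-en-1-yl)-4H-chromen-4-one | CC(C)=CCc1c(O)ccc(-c2oc3cc(O)cc(O)c3c(=O)c2CC=C(C)C)c1O | target

## Step count and risk

Total: 10 steps. Longest linear sequence: 7 steps (steps 1, 2, 3, 4, 5, 9, 10). Steps 6–8 form a three-step side branch.

**Step 9 (key step).** The most likely failure is that the intramolecular olefination stalls. The ylide carbon is stabilised and fully substituted, and the ester carbonyl is electron-rich and flanked by an ortho allyloxy group, so addition may be slow, and the aroyl group may be lost by acyl transfer or hydrolysis on work-up instead. The fallback abandons the ylide and builds ring C by an acyl shift. It sets out from 10. Addition of (4-methylpent-3-en-1-yl)magnesium bromide, made from 11 and Mg, should open the acylal to 1-[2-hydroxy-4,6-bis(prop-2-en-1-yloxy)phenyl]-5-methylhex-4-en-1-one F1. Esterification of its phenol with 16 in pyridine would give 2-(5-methylhex-4-enoyl)-3,5-bis(prop-2-en-1-yloxy)phenyl 3-(3-methylbut-2-en-1-yl)-2,4-bis(prop-2-en-1-yloxy)benzoate F2. A Baker–Venkataraman rearrangement with KOtBu in THF would give 1-[2-hydroxy-4,6-bis(prop-2-en-1-yloxy)phenyl]-2-(3-methylbut-2-en-1-yl)-3-[3-(3-methylbut-2-en-1-yl)-2,4-bis(prop-2-en-1-yloxy)phenyl]propane-1,3-dione F3. Cyclodehydration with NaOAc in AcOH at 100 °C, tolerable here because no free phenol stands next to a prenyl group, comes back to the route at 18.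

**Step 8.** The most likely failure is sluggish acylation of the bulky ylide at the hindered, electron-rich acylal carbonyl, together with loss of ylide to the ketone set free (olefination or enolisation). The fallback reverses the order of bond formation and uses the most reactive acyl donor. It sets out from 10. Hydrolysis with aqueous KOH should give 2-hydroxy-4,6-bis(prop-2-en-1-yloxy)benzoic acid F4. Acylation of its phenol with 16 in pyridine would give 2-{[3-(3-methylbut-2-en-1-yl)-2,4-bis(prop-2-en-1-yloxy)benzoyl]oxy}-4,6-bis(prop-2-en-1-yloxy)benzoic acid F5. The chloroenamine of step 9 would convert this to 2-{[3-(3-methylbut-2-en-1-yl)-2,4-bis(prop-2-en-1-yloxy)benzoyl]oxy}-4,6-bis(prop-2-en-1-yloxy)benzoyl chloride F6. Addition of F6 to two equivalents of 14 at −78 °C should acylate the ylide at the acid chloride in preference to the aryl ester. This comes back to the route at 17, which is heated to 18 as in step 9.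

**Step 3.** The most likely failure is poor regioselectivity of the sigmatropic shift (C5 instead of C3), with loss of the tertiary allyl group by elimination as a second drain. The fallback blocks C5. It sets out from 1. Bromination with NBS in MeCN should give methyl 5-bromo-2,4-dihydroxybenzoate F7. The conditions of steps 1–3 would then give methyl 5-bromo-2-hydroxy-4-[(2-methylbut-3-yn-2-yl)oxy]benzoate F8, methyl 5-bromo-2-hydroxy-4-[(2-methylbut-3-en-2-yl)oxy]benzoate F9 and, with C3 as the only open ortho position, methyl 5-bromo-2,4-dihydroxy-3-(3-methylbut-2-en-1-yl)benzoate F10. Reductive debromination with Pd(OAc)2, PPh3, HCO2H and Et3N in DMF at 80 °C comes back to the route at 5.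

**Step 10.** The most likely failure is incomplete cleavage of one of the four ethers, or C-allylation of the electron-rich ring A by the π-allyl complex once its phenoxides are free; air oxidation of the product is a further hazard. The fallback replaces the metal-catalysed ionisation by nucleophilic dealkylation. It sets out from 18 and uses NaSEt in DMF at 80 °C, an SN2 attack of thiolate on each allyl carbon with phenoxide as leaving group, under basic conditions that spare the prenyl groups. It comes back to the route at 19 and makes no new compound (F0).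

## Further compounds

F1 | step 9 | 1-[2-hydroxy-4,6-bis(prop-2-en-1-yloxy)phenyl]-5-methylhex-4-en-1-one | CC(C)=CCCC(=O)c1c(O)cc(OCC=C)cc1OCC=C
F2 | step 9 | 2-(5-methylhex-4-enoyl)-3,5-bis(prop-2-en-1-yloxy)phenyl 3-(3-methylbut-2-en-1-yl)-2,4-bis(prop-2-en-1-yloxy)benzoate | CC(C)=CCCC(=O)c1c(OC(=O)c2ccc(OCC=C)c(CC=C(C)C)c2OCC=C)cc(OCC=C)cc1OCC=C
F3 | step 9 | 1-[2-hydroxy-4,6-bis(prop-2-en-1-yloxy)phenyl]-2-(3-methylbut-2-en-1-yl)-3-[3-(3-methylbut-2-en-1-yl)-2,4-bis(prop-2-en-1-yloxy)phenyl]propane-1,3-dione | CC(C)=CCC(C(=O)c1c(O)cc(OCC=C)cc1OCC=C)C(=O)c1ccc(OCC=C)c(CC=C(C)C)c1OCC=C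
F4 | step 8 | 2-hydroxy-4,6-bis(prop-2-en-1-yloxy)benzoic acid | OC(=O)c1c(O)cc(OCC=C)cc1OCC=C
F5 | step 8 | 2-{[3-(3-methylbut-2-en-1-yl)-2,4-bis(prop-2-en-1-yloxy)benzoyl]oxy}-4,6-bis(prop-2-en-1-yloxy)benzoic acid | OC(=O)c1c(OC(=O)c2ccc(OCC=C)c(CC=C(C)C)c2OCC=C)cc(OCC=C)cc1OCC=C
F6 | step 8 | 2-{[3-(3-methylbut-2-en-1-yl)-2,4-bis(prop-2-en-1-yloxy)benzoyl]oxy}-4,6-bis(prop-2-en-1-yloxy)benzoyl chloride | ClC(=O)c1c(OC(=O)c2ccc(OCC=C)c(CC=C(C)C)c2OCC=C)cc(OCC=C)cc1OCC=C
F7 | step 3 | methyl 5-bromo-2,4-dihydroxybenzoate | COC(=O)c1cc(Br)c(O)cc1O
F8 | step 3 | methyl 5-bromo-2-hydroxy-4-[(2-methylbut-3-yn-2-yl)oxy]benzoate | COC(=O)c1cc(Br)c(OC(C)(C)C#C)cc1O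
F9 | step 3 | methyl 5-bromo-2-hydroxy-4-[(2-methylbut-3-en-2-yl)oxy]benzoate | COC(=O)c1cc(Br)c(OC(C)(C)C=C)cc1O
F10 | step 3 | methyl 5-bromo-2,4-dihydroxy-3-(3-methylbut-2-en-1-yl)benzoate | COC(=O)c1cc(Br)c(O)c(CC=C(C)C)c1O
F0 | step 10 | none | none
A1 | alternative 1 | 5,7-bis(methoxymethoxy)-2-[2,4-bis(methoxymethoxy)-3-(3-methylbut-2-en-1-yl)phenyl]-4H-chromen-4-one | COCOc1cc(OCOC)c2c(c1)oc(-c1ccc(OCOC)c(CC=C(C)C)c1OCOC)cc2=O
A2 | alternative 1 | 3-iodo-5,7-bis(methoxymethoxy)-2-[2,4-bis(methoxymethoxy)-3-(3-methylbut-2-en-1-yl)phenyl]-4H-chromen-4-one | COCOc1cc(OCOC)c2c(c1)oc(-c1ccc(OCOC)c(CC=C(C)C)c1OCOC)c(I)c2=O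
A3 | alternative 2 | 7-[(tert-butyldimethylsilyl)oxy]-2-{4-[(tert-butyldimethylsilyl)oxy]-3-(3-methylbut-2-en-1-yl)-2-[(3-methylbut-2-en-1-yl)oxy]phenyl}-5-hydroxy-4H-chromen-4-one | CC(C)=CCOc1c(CC=C(C)C)c(O[Si](C)(C)C(C)(C)C)ccc1-c1cc(=O)c2c(O)cc(O[Si](C)(C)C(C)(C)C)cc2o1
A4 | alternative 3 | ethyl 2-[3-(3-methylbut-2-en-1-yl)-2,4-bis(triisopropylsilyloxy)benzoyl]-5-methylhex-4-enoate | CCOC(=O)C(CC=C(C)C)C(=O)c1ccc(O[Si](C(C)C)(C(C)C)C(C)C)c(CC=C(C)C)c1O[Si](C(C)C)(C(C)C)C(C)C
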